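Assumption: the target is taken as the open-chain keto acid that its SMILES shows; its cyclic hemiketal tautomer is treated as the same substance in equilibrium.

Atom bookkeeping: the carboxyl carbon of 1 becomes the C2′ ketone, so eleven methylenes separate C2′ from the terminal oxygen in every compound from 3 to 19, as the target requires. No structure needed changing.

Design remark: the ketal-protected acyl unit is brought in as Weinreb amide 7, not as a free acid or active ester. This saves a hydrolysis and an activation and gives the least enolisable acyl donor. The aromatisation is finished with AcOH instead of mineral acid so that the dioxolane is still present in 16.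

## Structural features

Target 19 has one benzene ring and one unbranched side chain. In benzoic acid numbering the carboxyl group sits on C1, a free hydroxyl on C2, a methoxyl on C4 and the chain on C6, while C3 and C5 carry hydrogen. The chain is joined to the ring through the benzylic methylene C1′ and has a ketone at C2′, eleven methylenes C3′ to C13′ and a primary hydroxyl on C13′. There is no stereocentre, hence no neighbouring stereocentres, and the task is one of regiochemistry and chemoselectivity. The fragile region is the ortho pairing of the C1 carboxyl with the C2′ ketone: acid or heat can close the ketone oxygen onto the carboxyl and dehydrate the hemiketal to an isocoumarin, C1′ is acidified by ring and ketone together, and the electron-rich salicylic acid can lose CO2 when heated with acid. The real difficulty is to set the 1,2,4,6 pattern of four different substituents, to methylate O4 but not O2, and to free the acid and the C13′ alcohol at the end without starting that lactonisation. The key step uses the alternating oxygenation at C1 (as its carboxyl), C2 and C4 together with the carbon substituent on C6. These atoms coincide with the ester carbon, the two inner ketones and the outer ketone of a folded 3,5,7-triketo ester, so one aldol bond between C1 and C6 closes the ring with every oxygen already in place.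

## Logic of the disconnections

19 to 18. The two O–CH2Ph bonds are cut, one at the C1 carboxyl and one at O13′. Both polar groups are then released last, in one neutral reductive step, so that no acid or base meets the ortho keto acid. The gain is that the carboxyl cannot lactonise and the primary alcohol cannot be acylated in any earlier step. The forward step must remove both benzyl groups without touching the C2′ ketone or the arene.

18 to 17. The C2′ carbonyl is returned to its cyclic ketal (two C2′–O bonds). A free C2′ ketone would act as a fourth carbonyl during ring formation and would make C1′ doubly activated. The gain is an inert chain through all carbanion chemistry. The forward hydrolysis must be mild enough that the freed ketone does not attack the neighbouring ester.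

17 to 16. The O4–CH3 bond is cut. The two phenols differ because O2–H is hydrogen-bonded to the ester carbonyl and O4–H is not. The gain is that the unmethylated resorcylate is exactly what the ring-forming step delivers. The forward step must stop at mono-methylation on O4.

16 to 11 and 12, through 15, 14 and 13. The ring bond C1–C6 and the ester C–O bond are cut. The arene is thereby replaced by a linear carbonyl chain that has no regiochemical problem of its own, with the reactive β-keto ester terminus stored in the heterocycle of 11 as a latent ketene. The forward step must fold in the aldol sense only, and the ketal must survive heat, carbonate and the acid finish.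

11 to 10 and 7. The C–C bond between the carbonyl that becomes ring C6 and the methylene that becomes ring C5 is cut, a 1,3-dicarbonyl retron. This splits the precursor into a small heterocyclic ketone and the complete side chain. The acyl donor must add once only and must resist enolisation, because enolisation would open the β-ketal.

10 to 8 and 9. The bond between the exocyclic methylene (future ring C3) and the acetyl carbonyl (future ring C4) is cut. Both partners are commercial. The forward acylation must go at the γ-carbon of the dienolate, not at the α-carbon or at oxygen, and must tolerate a product more acidic than the starting heterocycle.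

7 to 6. The two ketal C–O bonds are cut. The ketone has to be masked before strong base is used, and this leaves a simple β-keto amide. The forward step must ketalise the ketone and leave the amide alone.

6 to 3 and 4, through 5. The C–C bond between the future C2′ and the future C1′ is cut, together with the amide C–N bond. This is a two-carbon homologation of a fatty acid in which 4 supplies C1′ and the carbon that becomes ring C6. The forward sequence needs C-acylation followed by ring fragmentation with capture by the amine.

3 to 1, through 2. The O–benzyl bond at the terminal oxygen is cut. The free primary alcohol would be acylated in the homologation and would trap the ketene of the key step intramolecularly. Benzyl is chosen because it leaves together with the ester in the last step. The forward step must leave the carboxyl free.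

## Other disconnections considered

Alternative 1: The cut is the C6–C1′ bond of a preformed arene, and the forward step also forms the lactone C–O bond. 2-(Benzyloxy)-4-methoxybenzoic acid A1 and the sulfoxonium ylide dimethylsulfoxonium 13-(benzyloxy)-2-oxotridecylide A2 would be combined with [Cp*RhCl2]2, AgSbF6 and NaOAc. The carboxylate directs cleavage of the C6–H bond by trivalent rhodium, the ylide loses its sulfoxide to give a metal carbene, migratory insertion makes C6–C1′, and the resulting keto acid cyclodehydrates to the isocoumarin 8-(benzyloxy)-3-[11-(benzyloxy)undecyl]-6-methoxy-1H-isochromen-1-one A3. Hydroxide opening of the lactone and hydrogenolysis of both benzyl ethers would then lead to 19.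
- In its favour: the substitution pattern comes ready-made, C6–H is the only free position ortho to the carboxylate, and A2 derives from 3 in one or two operations.
- Against it here: A3 is the very lactone that the target must not become, so the route has to end with a hydrolytic ring opening and an acidification during which re-closure is the downhill direction. The electron-rich, ortho-alkoxy benzoic acid is also a candidate for protodecarboxylation under cationic metal catalysis.
- Comparison: on structure the two plans are equal in regiochemical certainty, and the alternative is better in that O4 is methylated from the start. On mechanism it decorates an arene by carbene insertion where the chosen plan builds the arene by ionic aldol chemistry. On step economy the alternative is better, at about six to eight operations against nine. The chosen plan is preferred because it keeps C2′ masked until the ester is the only neighbour and releases the open keto acid under neutral conditions.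

Alternative 2: The cuts are the C6–C1′ bond and the C1–carboxyl bond, made together. CsF would release the aryne from 3,5-dimethoxy-2-(trimethylsilyl)phenyl trifluoromethanesulfonate A4, and dimethyl malonate A5 would insert its C–C bond across the triple bond to give methyl 2,4-dimethoxy-6-(2-methoxy-2-oxoethyl)benzoate A6. The enolate carbon adds at the aryne carbon remote from the flanking methoxyl, and the aryl anion then takes the ester carbon.
- In its favour: two ortho carbon substituents are installed in one mild operation with predictable orientation, and no sensitive polycarbonyl chain is handled. On handling this is better than the chosen plan.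
- Against it here: A6 carries the wrong state at four sites. The aliphatic ester must be told apart from the aromatic one and extended by the twelve-carbon unit. The C2 methyl ether must be cleaved selectively beside the C4 one. The doubly ortho-substituted methyl benzoate must be cleaved under forcing conditions with an enolisable 2-oxoalkyl group next to it. A4 itself needs several steps.
- Comparison: on structure the two plans are equal for the ring pattern, but the alternative leaves all oxygen differentiation for later. On mechanism it is a nucleophilic aryne addition with acyl transfer against an aldol condensation. On step economy it is clearly longer than the chosen plan.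

Alternative 3: The cuts are the ring bonds C1–C2 and C5–C6. The diene 1,3-dimethoxy-1-(trimethylsilyloxy)buta-1,3-diene A7 would add on heating to the ynoate benzyl 4-[2-(11-(benzyloxy)undecyl)-1,3-dioxolan-2-yl]but-2-ynoate A8. The nucleophilic CH2 terminus of A7 bonds to the β-carbon of A8, and elimination of the acetal methoxy group on acidic work-up gives benzyl 6-{[2-(11-(benzyloxy)undecyl)-1,3-dioxolan-2-yl]methyl}-2-hydroxy-4-methoxybenzoate A9, which is identical with 17.
- In its favour: A9 arrives with O4 already methylated and O2 free, so the phenol differentiation step is not needed. On this point the alternative is better. Steps 8 and 9 of the chosen route would finish the synthesis unchanged.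
- Against it here: a β-alkyl ynoate whose β-substituent is branched next to a ketal is a slow dienophile, while A7 is thermally and hydrolytically labile. The acidic work-up meets the dioxolane. The preparation of A8 passes through a β,γ-alkynyl ketone stage that isomerises easily before it can be ketalised.
- Comparison: on structure the alternative is slightly better because of the built-in methyl ether. On mechanism it is a polarity-controlled [4+2] addition with aromatising elimination, as against thermal ketene capture and aldol. On step economy the two are about equal. The chosen plan is preferred because each of its steps before the ring formation is a routine carbonyl reaction.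

Key step: step 6

Step 1
Reactants: 1 12-hydroxydodecanoic acid
Product: 3 12-(benzyloxy)dodecanoic acid, via benzyl 12-(benzyloxy)dodecanoate 2 (not isolated)
Conditions: NaH (3 equiv), BnBr (2.3 equiv), nBu4NI (cat.), THF–DMF, 0 °C → rt; then NaOH, MeOH–H2O, 60 °C; aq HCl
Reagents that add atoms: benzyl bromide, BrCc1ccccc1; sodium hydroxide, [Na+].[OH-]
Why: Williamson alkylation of alkoxide and carboxylate is driven to completion with excess base and bromide, and hydroxide then cleaves only the benzyl ester by acyl substitution, so the ether acid should result without a selectivity problem.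

Step 2
Reactants: 3 12-(benzyloxy)dodecanoic acid; 4 Meldrum's acid (2,2-dimethyl-1,3-dioxane-4,6-dione)
Product: 6 14-(benzyloxy)-N-methoxy-N-methyl-3-oxotetradecanamide, via acyl Meldrum's acid 5 (not isolated)
Conditions: DCC (1.1 equiv), DMAP (1.5 equiv), CH2Cl2, 0 °C → rt; filtration, aq KHSO4 wash; then MeNH(OMe)·HCl (1.5 equiv), Et3N (1.5 equiv), PhMe, 80 °C
Reagents that add atoms: N,O-dimethylhydroxylamine hydrochloride, CNOC.Cl
Why: Carbodiimide-mediated C-acylation of 4 gives 5, which on heating fragments with loss of acetone and CO2 through an acylketene that the amine captures (aminolysis of an acyl Meldrum's acid), so the β-keto Weinreb amide should form in one operation.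

Step 3
Reactants: 6 14-(benzyloxy)-N-methoxy-N-methyl-3-oxotetradecanamide
Product: 7 2-[2-(11-(benzyloxy)undecyl)-1,3-dioxolan-2-yl]-N-methoxy-N-methylacetamide
Conditions: HO(CH2)2OH (5 equiv), p-TsOH·H2O (cat.), PhMe, reflux, Dean–Stark
Reagents that add atoms: ethylene glycol, OCCO
Why: Acid-catalysed ketalisation with azeotropic removal of water should convert the ketone only, since the amide carbonyl does not ketalise and the benzyl ether is inert to these conditions.

Step 4
Reactants: 8 2,2,6-trimethyl-4H-1,3-dioxin-4-one; 9 acetyl chloride
Product: 10 6-(2-oxopropyl)-2,2-dimethyl-4H-1,3-dioxin-4-one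
Conditions: 8 (2 equiv), LiN(SiMe3)2 (2 equiv), THF, −78 °C; 9 (1 equiv), −78 → −20 °C; 1 M aq HCl
Reagents that add atoms: none
Why: Vinylogous Claisen-type acylation of the lithium dienolate of 8 at its γ-carbon is the established entry to keto-dioxinones, and the second equivalent of dienolate absorbs the proton of the more acidic product.

Step 5
Reactants: 10 6-(2-oxopropyl)-2,2-dimethyl-4H-1,3-dioxin-4-one; 7 2-[2-(11-(benzyloxy)undecyl)-1,3-dioxolan-2-yl]-N-methoxy-N-methylacetamide
Product: 11 6-{5-[2-(11-(benzyloxy)undecyl)-1,3-dioxolan-2-yl]-2,4-dioxopentyl}-2,2-dimethyl-4H-1,3-dioxin-4-one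
Conditions: 10 (1.5 equiv), LiN(iPr)2 (3.1 equiv), THF, −78 → −40 °C; 7 (1 equiv), −78 → −10 °C; AcOH, −78 °C
Reagents that add atoms: none
Why: Claisen-type acylation of a 1,3-dicarbonyl dianion at its terminal, more reactive carbanion; the chelated tetrahedral adduct of the Weinreb amide should prevent double addition and keep the diketone from quenching the dianion, and the weakly acidic amide α-hydrogens limit enolisation toward opening of the β-ketal.

Step 6
Reactants: 11 6-{5-[2-(11-(benzyloxy)undecyl)-1,3-dioxolan-2-yl]-2,4-dioxopentyl}-2,2-dimethyl-4H-1,3-dioxin-4-one; 12 benzyl alcohol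
Product: 16 benzyl 6-{[2-(11-(benzyloxy)undecyl)-1,3-dioxolan-2-yl]methyl}-2,4-dihydroxybenzoate, via acylketene 13 (not isolated), via benzyl triketo ester 14 (not isolated), via aldol adduct 15 (not isolated)
Conditions: 12 (1.5 equiv), PhMe (dilute), 110 °C; concentrate; Cs2CO3, iPrOH–CH2Cl2, rt; then AcOH, rt
Reagents that add atoms: none
Why: At 110 °C the dioxinone ring of 11 undergoes a retro-[4+2] fragmentation that expels acetone and leaves acylketene 13, and 12 adds across the ketene C=O to give the benzyl 3,5,7-triketo ester 14. Cs2CO3 then deprotonates C2 of 14, the carbon between the ester and the first ketone, and this enolate adds to the C7 ketone to give cyclic aldol 15, which creates the ring bond C1–C6 of the arene. The ring closes in the 6-(enolexo)-exo-trig mode, and AcOH brings about loss of water from 15 and enolisation of the two remaining ring ketones to the phenols of 16. The closest known reaction type is the thermolysis of diketo-dioxinones in the presence of an alcohol followed by base- and acid-promoted aldol aromatisation to resorcylate esters, the laboratory counterpart of polyketide folding. No stereocentre is created, since the two of 15 form without control and vanish on aromatisation. The step needs the C2-to-C7 aldol to win over Claisen closure of C6 onto the ester, over O-cyclisation to pyranones and over any reaction of the chain ketone. A mild carbonate base, the poor leaving-group ability of benzyl oxide and the base-before-acid order favour the aldol, while the dioxolane removes C2′ from the carbonyl array and leaves its flanking CH2 too weakly acidic for carbonate. AcOH instead of mineral acid is chosen for the finish so that the dioxolane is still in place in 16.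

Step 7
Reactants: 16 benzyl 6-{[2-(11-(benzyloxy)undecyl)-1,3-dioxolan-2-yl]methyl}-2,4-dihydroxybenzoate
Product: 17 benzyl 6-{[2-(11-(benzyloxy)undecyl)-1,3-dioxolan-2-yl]methyl}-2-hydroxy-4-methoxybenzoate
Conditions: MeI (1.2 equiv), K2CO3 (1.2 equiv), acetone, rt
Reagents that add atoms: methyl iodide, CI
Why: Williamson methylation should go at O4 only, because the para hydroxyl is the more acidic, unencumbered phenol while O2–H is held in a hydrogen bond to the ester carbonyl and is the poorer nucleophile.

Step 8
Reactants: 17 benzyl 6-{[2-(11-(benzyloxy)undecyl)-1,3-dioxolan-2-yl]methyl}-2-hydroxy-4-methoxybenzoate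
Product: 18 benzyl 6-[13-(benzyloxy)-2-oxotridecyl]-2-hydroxy-4-methoxybenzoate
Conditions: 1 M aq HCl, THF, rt
Reagents that add atoms: water, O
Why: Acid-catalysed hydrolysis of a dialkyl ketone dioxolane proceeds at room temperature in dilute acid, conditions under which the benzyl ester, benzyl ether and aryl methyl ether are stable and lactonisation onto the ester should remain slow.

Step 9
Reactants: 18 benzyl 6-[13-(benzyloxy)-2-oxotridecyl]-2-hydroxy-4-methoxybenzoate
Product: 19 2-hydroxy-6-(13-hydroxy-2-oxotridecyl)-4-methoxybenzoic acid
Conditions: H2 (1 atm), Pd/C (10%), EtOAc, rt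
Reagents that add atoms: none
Why: Catalytic hydrogenolysis should cleave the benzyl ester and the primary benzyl ether together while the aliphatic ketone and the arene are not reduced at atmospheric pressure, and the neutral medium releases the keto acid without acid or heat that would dehydrate it to the isocoumarin.

Compound list

1 | 12-hydroxydodecanoic acid | OCCCCCCCCCCCC(=O)O | starting material
2 | benzyl 12-(benzyloxy)dodecanoate (not isolated) | O=C(OCc1ccccc1)CCCCCCCCCCCOCc1ccccc1 | intermediate
3 | 12-(benzyloxy)dodecanoic acid | OC(=O)CCCCCCCCCCCOCc1ccccc1 | intermediate
4 | Meldrum's acid (2,2-dimethyl-1,3-dioxane-4,6-dione) | CC1(C)OC(=O)CC(=O)O1 | starting material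
5 | 5-[12-(benzyloxy)-1-hydroxydodecylidene]-2,2-dimethyl-1,3-dioxane-4,6-dione (acyl Meldrum's acid, not isolated) | CC1(C)OC(=O)C(=C(O)CCCCCCCCCCCOCc2ccccc2)C(=O)O1 | intermediate
6 | 14-(benzyloxy)-N-methoxy-N-methyl-3-oxotetradecanamide | CON(C)C(=O)CC(=O)CCCCCCCCCCCOCc1ccccc1 | intermediate
7 | 2-[2-(11-(benzyloxy)undecyl)-1,3-dioxolan-2-yl]-N-methoxy-N-methylacetamide | CON(C)C(=O)CC1(CCCCCCCCCCCOCc2ccccc2)OCCO1 | intermediate
8 | 2,2,6-trimethyl-4H-1,3-dioxin-4-one | CC1=CC(=O)OC(C)(C)O1 | starting material
9 | acetyl chloride | CC(Cl)=O | starting material
10 | 6-(2-oxopropyl)-2,2-dimethyl-4H-1,3-dioxin-4-one | CC(=O)CC1=CC(=O)OC(C)(C)O1 | intermediate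
11 | 6-{5-[2-(11-(benzyloxy)undecyl)-1,3-dioxolan-2-yl]-2,4-dioxopentyl}-2,2-dimethyl-4H-1,3-dioxin-4-one | CC1(C)OC(=O)C=C(CC(=O)CC(=O)CC2(CCCCCCCCCCCOCc3ccccc3)OCCO2)O1 | intermediate
12 | benzyl alcohol | OCc1ccccc1 | starting material
13 | 8-[2-(11-(benzyloxy)undecyl)-1,3-dioxolan-2-yl]oct-1-ene-1,3,5,7-tetraone (acylketene, not isolated) | O=C=CC(=O)CC(=O)CC(=O)CC1(CCCCCCCCCCCOCc2ccccc2)OCCO1 | intermediate
14 | benzyl 8-[2-(11-(benzyloxy)undecyl)-1,3-dioxolan-2-yl]-3,5,7-trioxooctanoate (not isolated) | O=C(OCc1ccccc1)CC(=O)CC(=O)CC(=O)CC2(CCCCCCCCCCCOCc3ccccc3)OCCO2 | intermediate
15 | benzyl 2-{[2-(11-(benzyloxy)undecyl)-1,3-dioxolan-2-yl]methyl}-2-hydroxy-4,6-dioxocyclohexane-1-carboxylate (aldol adduct, configuration not controlled, not isolated) | O=C(OCc1ccccc1)C1C(=O)CC(=O)CC1(O)CC2(CCCCCCCCCCCOCc3ccccc3)OCCO2 | intermediate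
16 | benzyl 6-{[2-(11-(benzyloxy)undecyl)-1,3-dioxolan-2-yl]methyl}-2,4-dihydroxybenzoate | O=C(OCc1ccccc1)c2c(O)cc(O)cc2CC3(CCCCCCCCCCCOCc4ccccc4)OCCO3 | intermediate
17 | benzyl 6-{[2-(11-(benzyloxy)undecyl)-1,3-dioxolan-2-yl]methyl}-2-hydroxy-4-methoxybenzoate | O=C(OCc1ccccc1)c2c(O)cc(OC)cc2CC3(CCCCCCCCCCCOCc4ccccc4)OCCO3 | intermediate
18 | benzyl 6-[13-(benzyloxy)-2-oxotridecyl]-2-hydroxy-4-methoxybenzoate | O=C(OCc1ccccc1)c2c(O)cc(OC)cc2CC(=O)CCCCCCCCCCCOCc3ccccc3 | intermediate
19 | 2-hydroxy-6-(13-hydroxy-2-oxotridecyl)-4-methoxybenzoic acid | COc1cc(O)c(C(=O)O)c(CC(=O)CCCCCCCCCCCO)c1 | target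

Total step count: 9. Longest linear sequence: 8 steps (steps 1, 2, 3, 5, 6, 7, 8 and 9); step 4 is a one-step branch that supplies 10.

Least certain steps

Step 6 (key step). The most likely failure is diversion of the triketo ester into O-cyclisation to a pyranone or into Claisen closure before the aldol takes place, because the chain is enolisable at three positions and several six-membered closures are within reach. A second failure is partial loss of the dioxolane if the dehydration of the aldol needs more than a weak acid. Fallback: starting from 11, the ring is closed without generating the ketene. Et3N in CH2Cl2 should promote attack of the dioxinone C5 carbon on the terminal ketone and, after loss of water, give 5-{[2-(11-(benzyloxy)undecyl)-1,3-dioxolan-2-yl]methyl}-7-hydroxy-2,2-dimethyl-4H-1,3-benzodioxin-4-one F1, in which the same C1–C6 ring bond has been formed. Methylation of its only phenol (MeI, K2CO3, acetone) gives 5-{[2-(11-(benzyloxy)undecyl)-1,3-dioxolan-2-yl]methyl}-7-methoxy-2,2-dimethyl-4H-1,3-benzodioxin-4-one F2. Opening of the acetonide with 12 and NaH in THF, with loss of acetone, returns to the route at 17, so that step 7 is not needed.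

Step 5. The most likely failure is deprotonation of 7 next to the amide by the strongly basic dianion in place of addition, followed by β-elimination that opens the dioxolane. Slow acylation at the hindered, neopentyl-like carbonyl would give this side path more time. Fallback: starting from 7, reduction with iBu2AlH (THF, −78 °C) gives 2-[2-(11-(benzyloxy)undecyl)-1,3-dioxolan-2-yl]acetaldehyde F3, a far more electrophilic partner. Aldol addition of the dianion of 10 (LiN(iPr)2, THF, −78 °C) gives 6-{5-[2-(11-(benzyloxy)undecyl)-1,3-dioxolan-2-yl]-4-hydroxy-2-oxopentyl}-2,2-dimethyl-4H-1,3-dioxin-4-one F4 as a racemate, and oxidation with Dess–Martin periodinane returns to the route at 11.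

Step 4. The most likely failure is low conversion through proton transfer from the more acidic product to unreacted dienolate, together with competing O-acylation and double acylation by the very reactive acid chloride. Fallback: starting from 8, enolisation and silylation (LiN(iPr)2, Me3SiCl, THF, −78 °C) give [(2,2-dimethyl-6-methylidene-6H-1,3-dioxin-4-yl)oxy]trimethylsilane F5. A vinylogous Mukaiyama aldol addition to acetaldehyde (BF3·OEt2, CH2Cl2, −78 °C) gives racemic 6-(2-hydroxypropyl)-2,2-dimethyl-4H-1,3-dioxin-4-one F6, and Dess–Martin oxidation returns to the route at 10.

Step 8. The most likely failure is acid-promoted closure of the freed C2′ ketone, through its enol or hydrate oxygen, onto the neighbouring benzyl ester with expulsion of the benzyl oxygen, which is lactonisation toward the isocoumarin series. If the acid is kept too weak, the hydrolysis may stay incomplete. Fallback: the order of the last two operations is reversed. Starting from 17, hydrogenolysis (H2, Pd/C, EtOAc) gives 2-hydroxy-6-{[2-(11-hydroxyundecyl)-1,3-dioxolan-2-yl]methyl}-4-methoxybenzoic acid F7, in which no ester leaving group remains. Hydrolysis of its dioxolane in wet acetone with catalytic pyridinium p-toluenesulfonate, assisted by the neighbouring carboxylic acid, then gives 19 directly.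

Further compounds

F1 | step 6 | 5-{[2-(11-(benzyloxy)undecyl)-1,3-dioxolan-2-yl]methyl}-7-hydroxy-2,2-dimethyl-4H-1,3-benzodioxin-4-one | CC1(C)OC(=O)c2c(O1)cc(O)cc2CC3(CCCCCCCCCCCOCc4ccccc4)OCCO3
F2 | step 6 | 5-{[2-(11-(benzyloxy)undecyl)-1,3-dioxolan-2-yl]methyl}-7-methoxy-2,2-dimethyl-4H-1,3-benzodioxin-4-one | CC1(C)OC(=O)c2c(O1)cc(OC)cc2CC3(CCCCCCCCCCCOCc4ccccc4)OCCO3
F3 | step 5 | 2-[2-(11-(benzyloxy)undecyl)-1,3-dioxolan-2-yl]acetaldehyde | O=CCC1(CCCCCCCCCCCOCc2ccccc2)OCCO1
F4 | step 5 | 6-{5-[2-(11-(benzyloxy)undecyl)-1,3-dioxolan-2-yl]-4-hydroxy-2-oxopentyl}-2,2-dimethyl-4H-1,3-dioxin-4-one (racemic) | CC1(C)OC(=O)C=C(CC(=O)CC(O)CC2(CCCCCCCCCCCOCc3ccccc3)OCCO2)O1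
F5 | step 4 | [(2,2-dimethyl-6-methylidene-6H-1,3-dioxin-4-yl)oxy]trimethylsilane | C=C1C=C(O[Si](C)(C)C)OC(C)(C)O1
F6 | step 4 | 6-(2-hydroxypropyl)-2,2-dimethyl-4H-1,3-dioxin-4-one (racemic) | CC(O)CC1=CC(=O)OC(C)(C)O1
F7 | step 8 | 2-hydroxy-6-{[2-(11-hydroxyundecyl)-1,3-dioxolan-2-yl]methyl}-4-methoxybenzoic acid | COc1cc(O)c(C(=O)O)c(CC2(CCCCCCCCCCCO)OCCO2)c1
A1 | alternative 1 | 2-(benzyloxy)-4-methoxybenzoic acid | COc1ccc(C(=O)O)c(OCc2ccccc2)c1
A2 | alternative 1 | dimethylsulfoxonium 13-(benzyloxy)-2-oxotridecylide | CS(C)(=O)=CC(=O)CCCCCCCCCCCOCc1ccccc1
A3 | alternative 1 | 8-(benzyloxy)-3-[11-(benzyloxy)undecyl]-6-methoxy-1H-isochromen-1-one | O=C1OC(CCCCCCCCCCCOCc4ccccc4)=Cc2cc(OC)cc(OCc3ccccc3)c21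
A4 | alternative 2 | 3,5-dimethoxy-2-(trimethylsilyl)phenyl trifluoromethanesulfonate | COc1cc(OC)c([Si](C)(C)C)c(OS(=O)(=O)C(F)(F)F)c1
A5 | alternative 2 | dimethyl malonate | COC(=O)CC(=O)OC
A6 | alternative 2 | methyl 2,4-dimethoxy-6-(2-methoxy-2-oxoethyl)benzoate | COC(=O)Cc1cc(OC)cc(OC)c1C(=O)OC
A7 | alternative 3 | 1,3-dimethoxy-1-(trimethylsilyloxy)buta-1,3-diene | C=C(OC)C=C(OC)O[Si](C)(C)C
A8 | alternative 3 | benzyl 4-[2-(11-(benzyloxy)undecyl)-1,3-dioxolan-2-yl]but-2-ynoate | O=C(OCc1ccccc1)C#CCC2(CCCCCCCCCCCOCc3ccccc3)OCCO2
A9 | alternative 3 | benzyl 6-{[2-(11-(benzyloxy)undecyl)-1,3-dioxolan-2-yl]methyl}-2-hydroxy-4-methoxybenzoate | O=C(OCc1ccccc1)c2c(O)cc(OC)cc2CC3(CCCCCCCCCCCOCc4ccccc4)OCCO3
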